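Its constants were chosen freely; the flask was simulated.

I started from the easy step: ring closure needs no partner, so each J closes at the same pace however little J is left.

    2 J → J2 (k1 = 5.87 /M/min, Ea1 = 76.0 kJ/mol)
    J → E (k2 = 0.0832 /min, Ea2 = 110 kJ/mol)
    E → L (k3 = 0.00137 /min, Ea3 = 127 kJ/mol)
    J ⇌ Q (K4 = 0.693, k4 = 0.0239 /min, Ea4 = 100 kJ/mol, ΔH4 = −59.0 kJ/mol)
    (constants at 90 °C)

| setting | south-west | east | south-east |
|---|---|---|---|
| J | 20 mM | 20 mM | 20 mM |
| temperature | 30 °C | 60 °C | 90 °C |
| time | 25 min | 25 min | 25 min |

- percent here means J units held: one J2 counts as two
- two of one species on the left: rate k times its square, two consumed each time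
- all constants are for 90 °C and move with temperature by the activation energies and enthalpies

1. the flask with the highest amount of E, in percent of the J charged ("all alike" if they lie within 1.5 percentage points) (south-west / east / south-east / all alike)
2. final E, as a percentage of the J charged, in south-west
3. final E, as a percentage of the J charged, in east
4. final E, as a percentage of the J charged, in south-east

Let x be J as a fraction of the charge. Ring closure removes x at x over the ring time, one over its constant. Dimerisation removes it at x squared over the dimer time, one over twice its constant times the charge. In south-east these times were 12.0 min and 4.26 min. Their ratio is 0.354: the ring number b, dimer time over ring time, a selectivity factor. At any moment, E takes b/(b+x) of the J leaving by these two routes.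

Heat raised b: it was 0.0382 in south-west and 0.129 in east, so I chose south-east. Both south-east times were shorter than the run, so I let x fall from one to zero and replaced it by its mean, half. That gave a share of 41.5%. Integrating properly gives b times the logarithm of one plus one over b, or 47.5%, so the mean read lower by 6 percentage points. My own reckoning stopped at that band, which is a share of what left by the two routes and not an amount, and it gave no amount for the two colder flasks; the forecast, which differs from it here, gave amounts.

The forecast named south-east, with 0.15%, 5.8% and 41% of the charge. Its ground: “Ring closure has a higher activation energy than dimerisation”.

The flask gave south-east, with 0.150%, 5.85% and 40.5%. At 25.0 min, south-east also held J2 48.1%, L 1.05%, Q 6.41% and J 3.96%. Counting E with L against J2, the reading is 46.3%, inside my band.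

In the neighbour like east at 75 °C, b is 0.218, and the mean gives a share of 30.4%. The run gave E 20.0% and J2 51.0%, with J 23% still there: a share of 28.3%.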